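The route rests on the bond of the cyclobutane that joins the bridgehead CH α to the enone carbonyl with the methyl-bearing quaternary carbon α to the tiglate carbinol: the two carbons sit between two oxygenated carbons (a 1,4-dioxygen pattern), so both can be enolate carbons. Intramolecular oxidative coupling of the bis-dienolate of a cis-fused bicyclo[5.4.0]undecadienedione forms this bond, closes the cyclobutane and thereby creates the bicyclo[3.1.1]heptenone and bicyclo[4.1.1]octenone rings with two stereocentres. The precursor arises from a catalytic enantioselective Diels–Alder desymmetrisation of 4,4-dimethylcyclohexadienone and a diazoethane ring expansion; the diester is set by an Evans–Tishchenko reduction.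

Key step: step 6

Remark: the 2-methylbut-2-enoate of the target is the (E) isomer (tiglate), as its SMILES encodes. For 6–8 the locants are those of the benzo[7]annulene skeleton: C1 = CH2 α' to the ring A carbonyl C2, C4a and C9a = ring-fusion carbons, C5 = CH(CH3) α' to the ring B carbonyl C6, C9 = C(CH3)2.

Step 1
Reactants: 1 4,4-dimethylcyclohex-2-en-1-one
Product: 2 4,4-dimethylcyclohexa-2,5-dien-1-one
Conditions: DDQ (1.3 equiv), 1,4-dioxane, reflux
Reagents that add atoms: none
Why: Quinone dehydrogenation of the enone through its dienol should give the achiral cross-conjugated dienone, a standard DDQ oxidation of 4,4-disubstituted cyclohexenones in which no stereocentre is formed.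

Step 2
Reactants: 3 (E)-pent-3-en-2-one
Product: 4 (E)-2-(triisopropylsilyloxy)penta-1,3-diene
Conditions: iPr3SiOTf, Et3N, CH2Cl2, 0 °C
Reagents that add atoms: triisopropylsilyl trifluoromethanesulfonate, CC(C)[Si](C(C)C)(C(C)C)OS(=O)(=O)C(F)(F)F
Why: Enol silylation with a silyl triflate and an amine should occur at the α'-methyl group and leave the (E)-propenyl unit untouched, giving the 2-silyloxy diene.

Step 3
Reactants: 2 4,4-dimethylcyclohexa-2,5-dien-1-one; 4 (E)-2-(triisopropylsilyloxy)penta-1,3-diene
Product: 5 (4aR,8S,8aS)-4,4,8-trimethyl-6-(triisopropylsilyloxy)-4a,5,8,8a-tetrahydronaphthalen-1(4H)-one (cis-fused)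
Conditions: (S)-B-(o-tolyl)-α,α-diphenylprolinol oxazaborolidine·Tf2NH (20 mol %), CH2Cl2, −78 → −40 °C
Reagents that add atoms: none
Why: A catalytic enantioselective Diels–Alder reaction with a chiral oxazaborolidinium Lewis acid should desymmetrise the two homotopic enone arms; the nucleophilic CH2 terminus of the diene bonds to the β-carbon next to C(CH3)2 and the CH(CH3) terminus to the α-carbon, suprafacial addition sets the cis ring fusion, the endo mode sets the temporary C8 methyl centre, and the catalyst enantiomer sets the absolute configuration (the mirror-image catalyst would be taken if the sense of induction proved opposite).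

Step 4
Reactants: 5 the cis-fused Diels–Alder adduct
Product: 6 cis-fused 4,5,9,9-tetramethyl-2-(triisopropylsilyloxy)-1,4,4a,5,9,9a-hexahydro-6H-benzo[7]annulen-6-one (C5 epimers)
Conditions: CH3CHN2 (Et2O solution, 1.5 equiv), Sc(OTf)3 (10 mol %), CH2Cl2/toluene, −78 °C
Reagents that add atoms: diazoethane, CC=[N+]=[N-]
Why: In this Lewis-acid-catalysed diazoalkane homologation (Tiffeneau–Demjanov-type ring expansion) diazoethane adds to the only ketone, and, as is usual for conjugated enones, the saturated α-carbon (the ring-fusion CH) rather than the vinylic one should migrate with retention, inserting CH(CH3) between the carbonyl and the ring fusion; the new C5 centre forms as an epimer mixture that is erased in step 6.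

Step 5
Reactants: 6 the ring-expanded silyl dienol ether
Product: 7 (4aS,9aR)-4,5,9,9-tetramethyl-4a,5,9,9a-tetrahydro-1H-benzo[7]annulene-2,6-dione (cis-fused bis-enone, C5 epimers)
Conditions: Pd(OAc)2 (1.1 equiv), MeCN, 40 °C
Reagents that add atoms: none
Why: Saegusa–Ito oxidation of the regiodefined silyl enol ether (palladium enolate, then β-hydride elimination towards C4) should give the β-methyl enone of ring A and remove the temporary C4 stereocentre, while the cis ring fusion is untouched.

Step 6
Reactants: 7 the cis-fused bis-enone
Product: 9 tricyclic bis-enone (4-methylbicyclo[3.1.1]hept-3-en-2-one whose bridge carbons C6, bearing CH3, and C7 are linked by a C(=O)–CH=CH–C(CH3)2 tether with the carbonyl on C6), via dilithium bis-dienolate 8 (not isolated)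
Conditions: LiN(iPr)2 (2.3 equiv), THF, −78 → −40 °C; then I2 (1.05 equiv), THF, −78 °C → rt, slow addition at high dilution
Reagents that add atoms: lithium diisopropylamide, [Li+].CC(C)[N-]C(C)C (supplies the lithium of 8 only; nothing from it remains in 9)
Why: Kinetic deprotonation of each enone occurs at α' (the C1 methylene of ring A; the C5 methine of ring B, the only acidic site of that ring because C9 is quaternary and C7 vinylic), so the cross-conjugated bis-dienolate 8 carries its nucleophilic carbons exactly at C1 and C5; iodine should then iodinate the more accessible C1 on the face anti to the C9a–C9 bond, and the tetrasubstituted C5 enolate on the opposite face displaces iodide (one-electron oxidation and radical–enolate union would give the same bond). The closest known reaction type is the iodine- or copper-mediated intramolecular oxidative coupling of ketone and ester dienolates to 1,4-dicarbonyl compounds, merged with the enolate alkylations that close the cyclobutane of bicyclo[3.1.1]heptanones. The cyclobutane closes in a 4-exo-tet mode (4-exo-trig in the radical variant), and the same bond completes the six-membered ring of the bicyclo[3.1.1]heptenone and the seven-membered ring of the bicyclo[4.1.1]octenone. Both new stereocentres, the bridgehead CH and the quaternary C–CH3, are fixed by the cis ring fusion, because C1 and C5 hang from the two fusion carbons on the same side and a four-membered ring cannot be trans-bridged. The step needs regioselective bis-enolisation, secured by kinetic α'-deprotonation of both enones, and intramolecular coupling, secured by dilution; the chief competitor is loss of HI from the α'-iodo ketone towards a phenol.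

Step 7
Reactants: 9 the tricyclic bis-enone
Product: 11 β-hydroxy ketone (tether now C(=O)–CH2–CH(OH)–C(CH3)2, carbinol next to C(CH3)2), via β-boryl ketone 10 (not isolated)
Conditions: B2pin2 (1.1 equiv), CuCl (5 mol %), NaOtBu (10 mol %), (R)-1-[(Sp)-2-(diphenylphosphino)ferrocenyl]ethyldicyclohexylphosphine (6 mol %), MeOH (2 equiv), THF, rt; then NaBO3·4H2O, THF/H2O, rt
Reagents that add atoms: bis(pinacolato)diboron, CC1(C)OB(OC1(C)C)B1OC(C)(C)C(C)(C)O1 (boron of 10); sodium perborate (used as tetrahydrate), [Na+].[O-]OB=O (oxygen of 11)
Why: Enantioselective conjugate borylation by a ligated monovalent copper–boryl species, then oxidation of the C–B bond with retention, should hydroxylate the β-monosubstituted cycloheptenone in preference to the β,β-disubstituted bridged enone; the two faces of the lower bridge are almost equivalent in 9, so the ligand is expected to set the new carbinol centre (the mirror-image ligand would be taken if the sense proved opposite).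

Step 8
Reactants: 11 the β-hydroxy ketone; 12 3-methylbutanal
Product: 13 hydroxy isovalerate (tether CH(OH)–CH2–CH(OC(=O)CH2CH(CH3)2)–C(CH3)2, free carbinol next to the quaternary C–CH3, 1,3-anti)
Conditions: 3-methylbutanal (6 equiv), SmI2 (30 mol %), THF, −10 °C
Reagents that add atoms: none
Why: In the Evans–Tishchenko reduction the hemiacetal formed from the hydroxyl and the aldehyde, held on trivalent samarium, delivers hydride to the ketone through a six-membered transition state, which should give the 1,3-anti carbinol, leave the isovaleryl group on the original hydroxyl and so differentiate the two oxygens; the enone is not a β-hydroxy ketone and is left alone.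

Step 9
Reactants: 13 the hydroxy isovalerate; 14 (E)-2-methylbut-2-enoyl chloride (tigloyl chloride)
Product: 15 CNP0194415.1 (target)
Conditions: DMAP (1.5 equiv), pyridine, CH2Cl2, 0 → 40 °C
Reagents that add atoms: none
Why: DMAP-catalysed acylation of the remaining hindered secondary alcohol should install the tiglate, the thermodynamically stable (E) isomer, without touching any stereocentre.

Compound list
1 | 4,4-dimethylcyclohex-2-en-1-one | CC1(C)CCC(=O)C=C1 | starting material
2 | 4,4-dimethylcyclohexa-2,5-dien-1-one | CC1(C)C=CC(=O)C=C1 | intermediate
3 | (E)-pent-3-en-2-one | C/C=C/C(C)=O | starting material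
4 | (E)-2-(triisopropylsilyloxy)penta-1,3-diene | C=C(O[Si](C(C)C)(C(C)C)C(C)C)/C=C/C | intermediate
5 | (4aR,8S,8aS)-4,4,8-trimethyl-6-(triisopropylsilyloxy)-4a,5,8,8a-tetrahydronaphthalen-1(4H)-one, cis-fused | CC(C)[Si](C(C)C)(C(C)C)OC1=C[C@H](C)[C@@H]2C(=O)C=CC(C)(C)[C@@H]2C1 | intermediate
6 | cis-fused 4,5,9,9-tetramethyl-2-(triisopropylsilyloxy)-1,4,4a,5,9,9a-hexahydro-6H-benzo[7]annulen-6-one, C5 epimers (centre left open) | CC(C)[Si](C(C)C)(C(C)C)OC1=C[C@H](C)[C@@H]2C(C)C(=O)C=CC(C)(C)[C@@H]2C1 | intermediate
7 | (4aS,9aR)-4,5,9,9-tetramethyl-4a,5,9,9a-tetrahydro-1H-benzo[7]annulene-2,6-dione, cis-fused, C5 epimers (centre left open) | O=C1C=C(C)[C@@H]2C(C)C(=O)C=CC(C)(C)[C@@H]2C1 | intermediate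
8 | dilithium bis-dienolate of 7 (enolate carbons C1 and C5) | [Li+].[Li+].[O-]C1C=C(C)[C@@H]2C(C)=C([O-])C=CC(C)(C)[C@@H]2C=1 | intermediate (not isolated)
9 | tricyclic bis-enone: 4-methylbicyclo[3.1.1]hept-3-en-2-one with bridge carbons C6 (CH3) and C7 linked by C(=O)–CH=CH–C(CH3)2, ring stereocentres as in 15 | O=C1C=CC(C)(C)[C@@H]2[C@H]3C(=O)C=C(C)[C@@H]2[C@]31C | intermediate
10 | β-pinacolboryl ketone (boron on the carbon next to C(CH3)2) | O=C1C[C@@H](B2OC(C)(C)C(C)(C)O2)C(C)(C)[C@@H]3[C@H]4C(=O)C=C(C)[C@@H]3[C@]41C | intermediate (not isolated)
11 | β-hydroxy ketone (hydroxyl on the carbon next to C(CH3)2) | O=C1C[C@@H](O)C(C)(C)[C@@H]2[C@H]3C(=O)C=C(C)[C@@H]2[C@]31C | intermediate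
12 | 3-methylbutanal | CC(C)CC=O | starting material
13 | 1,3-anti hydroxy isovalerate (free carbinol next to the quaternary C–CH3) | O[C@@H]1C[C@@H](OC(=O)CC(C)C)C(C)(C)[C@@H]2[C@H]3C(=O)C=C(C)[C@@H]2[C@]31C | intermediate
14 | (E)-2-methylbut-2-enoyl chloride | C/C=C(\C)C(Cl)=O | starting material
15 | CNP0194415.1 | C/C=C(\C)C(=O)O[C@@H]1C[C@@H](OC(=O)CC(C)C)C(C)(C)[C@@H]2[C@H]3C(=O)C=C(C)[C@@H]2[C@]31C | target

Total step count: 9. Longest linear sequence: 8 steps (steps 1 and 3 to 9, from compound 1); step 2 is a one-step branch.

Steps most likely to fail

Step 6. Elimination of HI from the transient α'-iodo ketone, with aromatisation of ring A, or intermolecular coupling may outrun the strained four-membered closure. The fallback sets out from 7 and comes back at 9. Compound 7 would be converted with LiN(iPr)2 (2.3 equiv) and Me3SiCl in THF at −78 °C into the isolated bis(trimethylsilyl) dienol ether F1. F1 would then be oxidised with (NH4)2Ce(NO3)6 (2.2 equiv) and NaHCO3 in MeCN at −30 °C. This replaces the dianion and iodine by a neutral substrate and a one-electron oxidant: the radical cation of one silyl enol ether attacks the other, and a second oxidation with loss of both silyl groups should give 9 (known oxidative coupling of silyl bis-enol ethers).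

Step 4. The reactive secondary diazoalkane may insert more than once, add as a dipole to the enone, or be consumed before it reaches the hindered conjugated ketone. The fallback sets out from 5 and comes back at 6. Compound 5 would be homologated with Me3SiCHN2 and AlMe3 in CH2Cl2 at −78 °C, which stops cleanly after one insertion, to give the α-trimethylsilyl cycloheptenone F2. K2CO3 in MeOH would remove the silyl group to give the cycloheptenone F3. LiN(iPr)2 and then MeI in THF at −78 °C would methylate F3 at its only enolisable position (α' of ring B; the ring A silyl enol ether carries no acidic hydrogen), giving 6.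

Step 7. The copper–boryl addition may be sluggish at the neopentyl β-carbon, or the facial selectivity may be poor if ligand and tricycle are mismatched. The fallback sets out from 9 and comes back at 11. Nucleophilic (Weitz–Scheffer) epoxidation of the cycloheptenone with tBuOOH and DBU in CH2Cl2 would give the epoxy ketone F4; its face isomer would be separated by chromatography. Reductive opening of F4 at the α-carbon with (PhSe)2, NaBH4 and AcOH in EtOH at 0 °C should give 11.

Further compounds
F1 | step 6 | bis(trimethylsilyl) dienol ether of 7 (silyloxy dienes at C1=C2 and C5=C6) | C[Si](C)(C)OC1C=C(C)[C@@H]2C(C)=C(O[Si](C)(C)C)C=CC(C)(C)[C@@H]2C=1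
F2 | step 4 | 5-(trimethylsilyl) analogue of 6 lacking the C5 methyl (α-silyl cycloheptenone) | CC(C)[Si](C(C)C)(C(C)C)OC1=C[C@H](C)[C@@H]2C([Si](C)(C)C)C(=O)C=CC(C)(C)[C@@H]2C1
F3 | step 4 | cis-fused 4,9,9-trimethyl-2-(triisopropylsilyloxy)-1,4,4a,5,9,9a-hexahydro-6H-benzo[7]annulen-6-one | CC(C)[Si](C(C)C)(C(C)C)OC1=C[C@H](C)[C@@H]2CC(=O)C=CC(C)(C)[C@@H]2C1
F4 | step 7 | α,β-epoxy ketone of 9 (epoxide on the cycloheptenone, oxygen on the face of the later hydroxyl) | O=C1[C@H]2O[C@H]2C(C)(C)[C@@H]3[C@H]4C(=O)C=C(C)[C@@H]3[C@]41C
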